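## Analysis of the target

The target is a 7-oxabicyclo[4.1.0]hept-3-en-2-one, that is, a cyclohexenone fused to an oxirane. The ring carbons are numbered here C1 (bearing the (E)-hept-1-enyl group), C2 (bearing the hydroxymethyl carbon C7), C3 (secondary carbinol), C4 (oxirane CH), C5 (fully substituted oxirane carbon carrying the (E)-2-methylbut-2-enoic acid chain) and C6 (ketone). C3, C4 and C5 are contiguous stereocentres, all R, with the C3 hydroxyl and the oxirane oxygen on the same face; since an oxirane can only be cis-fused to a six-membered ring, C5 follows from C4, and the real tasks are the absolute configuration at C3 and the C3/C4 relationship. The α,β-epoxy ketone lies inside a cross-conjugated dienone, and C3–H is γ to the C6 carbonyl and next to the oxirane, so base can remove it and the oxirane then opens by vinylogous β-elimination to a 6-hydroxycyclohexa-2,4-dienone that cannot be brought back. The synthesis is hard because of the quaternary oxirane carbon next to a ketone, the fully substituted C1=C2 alkene with four different carbon substituents, and the need to finish under nearly neutral conditions in the presence of a free acid and two allylic alcohols. The strategy rests on the C4–C5 oxirane being α,β to the C6 ketone: C5 can be the chlorine-bearing α-carbon of a ketone enolate, and C4 an aldehyde carbon whose neighbour C3 is the only stereocentre that must be bought. Because C1 is sp2, the ketone can enolise only toward C5, and a Z-configured C1=C2 alkene holds C6 and C3 on the same side, so an open chain is pre-folded for closing carbocycle and oxirane in one operation.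

## Retrosynthetic reasoning

**Protecting groups, 30 back to 27 by way of 29 and 28.** In 27 the C3 oxygen is carried as a triisopropylsilyl ether (bulky, a poor ligand for metal ions, slow to migrate to a neighbouring alkoxide), the C7 oxygen as a p-methoxybenzyl ether and the acid as its methyl ester. The ester is cleaved first, on the fully protected 27, to give 28. The benzyl-type ether is then removed oxidatively to give 29 while C3 is still silylated, so that the secondary allylic alcohol cannot be oxidised. The silyl ether of 29 goes last under slightly acidic fluoride conditions, so nothing basic touches the epoxy ketone once it exists.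

**Key disconnection, 27 back to 24.** The C4–C5 bond and the C5–O bond are cut. These are the only two bonds whose formation creates both rings and both remaining stereocentres, and the α,β-relationship of oxirane and ketone provides the polarity for them. What is gained is the acyclic precursor 24 with a single stereocentre. The forward reaction has to generate the C5 enolate 25 in the presence of the α-silyloxy aldehyde group, add it to C4 under the direction of C3, and let the alkoxide of 26 displace chloride.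

**C4 oxidation level and C5 chlorine, 24 back to 22 and 20.** Aldehyde 24 is traced to the primary triethylsilyl ether 22, which is oxidised directly, so a free C4 hydroxyl never stands beside the C6 ketone. The chlorine of 22 is traced to enolate 21 of ketone 20; regiochemistry is automatic because C5 is the only α-carbon with hydrogens.

**Side chain, 20 back to 17 and 18.** The C5–CH2 bond is cut. Allylation of enolate 19 of methyl ketone 17 with the commercial bromo ester 18 brings in the whole acid chain with its E alkene in one piece.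

**Acyl carbon C6, 17 back to 15 by way of 16.** C6 is carried as a methyl ester up to 15, because the ester is what activates the alkyne in the step that builds C1=C2. It is then turned into the methyl ketone by acyl substitution through Weinreb amide 16.

**The tetrasubstituted alkene, 15 back to 13 and 14, then 13 back to 7 and 9.** The C1–heptenyl bond is cut as a Suzuki coupling of iodide 13 with boronic acid 14, which keeps both alkene geometries. The C2–C7 bond and the C1–I bond are cut together: syn-carbocupration of ynoate 7 puts the new C7 group and the metal cis, so the ester (C6) ends cis to C3, which is the Z geometry the ring closure needs. The C7 oxygen must be a benzyl-type ether in 9, 10, 11 and 12, because an α-silyloxy carbanion would rearrange by a 1,2-shift of silicon from oxygen to carbon.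

**The stereocentre, 7 back to 5, 4, 3, 2 and 1.** C3 comes from (S)-glyceraldehyde acetonide 1; its formyl carbon becomes C2 and its CH2O carbon becomes C4. The descriptor changes from S to R at 2 only through the priority rules and stays R to the target. The acetonide is exchanged on the way from 3 to 5, at the dibromoalkene stage, before C6 exists as a carbonyl group. A free C3 hydroxyl cis to the ester would lactonise, and cis to the ketone it would form a hemiketal that dehydrates to a furan. The primary oxygen gets the silyl group that is later oxidised off, the secondary one the TIPS group.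

**The C7 reagent, 9 back to 8.** A Williamson etherification of the commercial stannyl carbinol 8.

## Alternatives that were turned down

**Alternative 1:** The C3–O and C4–O bonds are taken back to an arene. The forward key step is a whole-cell dioxygenase cis-dihydroxylation of 1-bromo-4-iodobenzene A1 to the diene diol A2, with iodine at C2 and bromine at C5.
- For it: one enzymatic step sets two C–O bonds enantioselectively, their cis relationship is exactly that of the target, and the two halogens are separate handles for C7 and the side chain. On the certainty of the C3/C4 relationship it is stronger than the chosen route, which relies on substrate control.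
- Against it: the enzyme discriminates the two flanking substituents mainly by size, and bromine and iodine differ little, so regio- and enantioselection are doubtful. No ring C–C bond, no C6 ketone, no heptenyl group and no quaternary C5 exist after the key step. C5 must change from an sp2 C–Br carbon into a quaternary carbon that receives both the chain and the C4 oxygen, and diene diols of this kind dimerise and dehydrate to phenols.
- Comparison: the sequence after the key step is long and redox-heavy. The chosen route assembles every carbon substituent first and forms both rings and two stereocentres in its last skeletal step.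

**Alternative 2:** The C6–C1 and C3–C2 bonds are cut as a [4+2] cycloaddition. The 2-borylated furan A3 and the ynal A4 would combine under a chiral Lewis acid to the oxygen-bridged adduct A5. Its bridgehead boron masks the C6 ketone and its oxygen bridge becomes the C3 hydroxyl.
- For it: it is the most convergent plan and is catalytic in chirality. Epoxidation from the exo face, syn to the oxygen bridge, would give the required cis relationship of C3–O and oxirane by geometry. On these points it is stronger than the chosen route.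
- Against it: furan–alkyne cycloadditions are reversible and slow, and a β-substituted ynal is a poor dienophile. A tetracoordinate boronate does not activate the furan or direct the regiochemistry, and enantioselective catalysis for such a fully substituted adduct is unproven. Oxygen-bridged dienes of this type aromatise under Lewis acids. Once the bridge is opened, C3 carries a carbinol hydrogen flanked by the C1=C2 and C4=C5 alkenes of a cross-conjugated dienone, and loss of that hydrogen aromatises the ring unless the oxirane is already in place.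
- Comparison: its key step needs three unproven selectivities (regio-, enantio-, and survival of the adduct). The chosen key step needs one (the face of C4) and starts from a precursor made by standard reactions.

**Alternative 3:** C1 is removed, cutting C1–C6 and C1–C2. Dibromocarbene would cyclopropanate the five-membered silyl enol ether A6 across C6=C2, and opening of the three-membered ring with loss of bromide and of the silyl group would enlarge the ring to the 2-bromo enone A7. The heptenyl group would then be attached by Suzuki coupling with 14.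
- For it: the sensitive dienone appears only at the very end through a robust coupling, and A6 can only be the C6=C2 regioisomer because C5 is quaternary. In postponing the diene it is stronger than the chosen route.
- Against it: A6 already contains all three stereocentres including the quaternary oxirane carbon, so the stereochemical problem is only moved to an earlier, unsolved part. Enolisation toward C2 on the way to A6 puts negative charge β to the C3 silyloxy group, which can then be expelled. Carbene generation and cyclopropane opening would have to be survived by an α,β-epoxy carbonyl system.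
- Comparison: the key step adds one carbon and no stereochemistry, and the route is linear and longer. The chosen key step creates two rings, two bonds and two stereocentres.

Key step: step 13

Remark on the chemistry: 21, 22, 23, 24 and 25 are mixtures at C5 or of enolate geometry and are written without a C5 descriptor, because C5 becomes trigonal in enolate 25; 26 is written as the one diastereomer that closes.

## Route

Step 1
Reactants: 1 (4S)-2,2-dimethyl-1,3-dioxolane-4-carbaldehyde [(S)-glyceraldehyde acetonide]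
Product: 2 (4R)-4-(2,2-dibromoethenyl)-2,2-dimethyl-1,3-dioxolane
Conditions: CBr4, PPh3, Et3N, CH2Cl2, 0 °C
Reagents that add atoms: carbon tetrabromide, BrC(Br)(Br)Br
Why: First stage of the Corey–Fuchs sequence, a Wittig reaction of the ylide formed from CBr4 and PPh3. The medium is not basic enough to enolise the α-alkoxy aldehyde, and Et3N protects the acetonide from acid.

Step 2
Reactants: 2 (4R)-4-(2,2-dibromoethenyl)-2,2-dimethyl-1,3-dioxolane
Product: 3 (2R)-4,4-dibromobut-3-ene-1,2-diol
Conditions: 80% aq. AcOH, 50 °C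
Reagents that add atoms: none
Why: Acid-catalysed acetal hydrolysis; the dibromoalkene is inert to aqueous acid. The acetonide is removed here so that the C3 hydroxyl is never free once a C6 carbonyl is cis to it.

Step 3
Reactants: 3 (2R)-4,4-dibromobut-3-ene-1,2-diol
Product: 4 (2R)-4,4-dibromo-1-[(triethylsilyl)oxy]but-3-en-2-ol
Conditions: TESCl (1.05 equiv), imidazole, CH2Cl2, −78 to −40 °C
Reagents that add atoms: chlorotriethylsilane, CC[Si](Cl)(CC)CC
Why: Selective silylation of the primary hydroxyl by steric discrimination at low temperature. The primary TES ether is the group that step 12 oxidises directly to the aldehyde.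

Step 4
Reactants: 4 (2R)-4,4-dibromo-1-[(triethylsilyl)oxy]but-3-en-2-ol
Product: 5 (2R)-4,4-dibromo-1-[(triethylsilyl)oxy]-2-[(triisopropylsilyl)oxy]but-3-ene
Conditions: TIPSOTf, 2,6-lutidine, CH2Cl2, −78 to 0 °C
Reagents that add atoms: triisopropylsilyl trifluoromethanesulfonate, CC(C)[Si](OS(=O)(=O)C(F)(F)F)(C(C)C)C(C)C
Why: Silyl triflate silylation of the secondary allylic alcohol. TIPS is chosen because it does not chelate and migrates only slowly to a neighbouring alkoxide, both of which matter in step 13.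

Step 5
Reactants: 5 (2R)-4,4-dibromo-1-[(triethylsilyl)oxy]-2-[(triisopropylsilyl)oxy]but-3-ene
Product: 7 methyl (4R)-5-[(triethylsilyl)oxy]-4-[(triisopropylsilyl)oxy]pent-2-ynoate, via alkynyllithium 6 (not isolated)
Conditions: n-BuLi (2.1 equiv), THF, −78 °C; ClCO2Me, −78 to −20 °C
Reagents that add atoms: methyl chloroformate, COC(=O)Cl
Why: Second stage of the Corey–Fuchs sequence: bromine–lithium exchange, 1,2-shift to the alkyne and deprotonation give 6, which is acylated on carbon. Silyl ethers tolerate n-BuLi at −78 °C and the stereocentre is not involved.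

Step 6
Reactants: 8 (tributylstannyl)methanol
Product: 9 tributyl{[(4-methoxybenzyl)oxy]methyl}stannane
Conditions: NaH, PMBCl, Bu4NI (cat.), THF/DMF, 0 °C to rt
Reagents that add atoms: 4-methoxybenzyl chloride, COc1ccc(CCl)cc1
Why: Williamson etherification of the primary alkoxide. A benzyl-type ether is used because the lithiated silyl ether would undergo the retro-Brook shift.

Step 7
Reactants: 9 tributyl{[(4-methoxybenzyl)oxy]methyl}stannane; 7 methyl (4R)-5-[(triethylsilyl)oxy]-4-[(triisopropylsilyl)oxy]pent-2-ynoate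
Product: 13 methyl (2E,4R)-2-iodo-3-{[(4-methoxybenzyl)oxy]methyl}-5-[(triethylsilyl)oxy]-4-[(triisopropylsilyl)oxy]pent-2-enoate, via alkoxymethyllithium 10 (not isolated), via Gilman cuprate 11 (not isolated), via alkenylcuprate 12 (not isolated)
Conditions: 9 (2.2 equiv), n-BuLi, THF, −78 °C; CuBr·SMe2 (1.1 equiv), −78 °C; 7, −78 °C; I2, THF, −78 °C
Reagents that add atoms: iodine, II
Why: Tin–lithium exchange gives the α-alkoxy organolithium 10, stable at −78 °C, and from it the Gilman cuprate 11. Syn-carbocupration of the ynoate puts CH2OPMB on C2 and copper on C1 cis to it. Iodinolysis with retention at −78 °C, before 12 can equilibrate through the allenolate, fixes CO2Me cis to C3.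

Step 8
Reactants: 13 methyl (2E,4R)-2-iodo-3-{[(4-methoxybenzyl)oxy]methyl}-5-[(triethylsilyl)oxy]-4-[(triisopropylsilyl)oxy]pent-2-enoate; 14 (E)-hept-1-en-1-ylboronic acid
Product: 15 methyl (2Z,4R)-2-[(1E)-hept-1-en-1-yl]-3-{[(4-methoxybenzyl)oxy]methyl}-5-[(triethylsilyl)oxy]-4-[(triisopropylsilyl)oxy]pent-2-enoate
Conditions: Pd(OAc)2 (5 mol %), SPhos (10 mol %), K3PO4, THF/H2O, 40 °C
Reagents that add atoms: none
Why: Suzuki–Miyaura coupling of an alkenyl iodide with an alkenylboronic acid, with retention of both alkene geometries. A bulky electron-rich phosphine is used for the hindered α-iodo enoate.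

Step 9
Reactants: 15 methyl (2Z,4R)-2-[(1E)-hept-1-en-1-yl]-3-{[(4-methoxybenzyl)oxy]methyl}-5-[(triethylsilyl)oxy]-4-[(triisopropylsilyl)oxy]pent-2-enoate
Product: 17 (3Z,5R)-3-[(1E)-hept-1-en-1-yl]-4-{[(4-methoxybenzyl)oxy]methyl}-6-[(triethylsilyl)oxy]-5-[(triisopropylsilyl)oxy]hex-3-en-2-one, via Weinreb amide 16 (not isolated)
Conditions: MeNH(OMe)·HCl, i-PrMgCl, THF, −20 to 0 °C; then MeMgCl, 0 °C to rt
Reagents that add atoms: methylmagnesium chloride, C[Mg]Cl
Why: The magnesium amide converts the ester into Weinreb amide 16 in the flask. Methyl Grignard addition gives a chelated tetrahedral intermediate that releases the ketone only on work-up, so there is no over-addition. The fully substituted β-carbon disfavours conjugate addition.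

Step 10
Reactants: 17 (3Z,5R)-3-[(1E)-hept-1-en-1-yl]-4-{[(4-methoxybenzyl)oxy]methyl}-6-[(triethylsilyl)oxy]-5-[(triisopropylsilyl)oxy]hex-3-en-2-one; 18 methyl (2E)-4-bromo-2-methylbut-2-enoate
Product: 20 methyl (2E,7Z,9R)-7-[(1E)-hept-1-en-1-yl]-8-{[(4-methoxybenzyl)oxy]methyl}-2-methyl-6-oxo-10-[(triethylsilyl)oxy]-9-[(triisopropylsilyl)oxy]deca-2,7-dienoate, via lithium enolate 19 (not isolated)
Conditions: LDA, THF, −78 °C; 18, DMPU, −78 to −40 °C
Reagents that add atoms: none
Why: Kinetic deprotonation of the methyl group gives the cross-conjugated enolate 19; C1 has no hydrogen and γ-deprotonation is slower at −78 °C. SN2 alkylation with the allylic bromide keeps its E geometry.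

Step 11
Reactants: 20 methyl (2E,7Z,9R)-7-[(1E)-hept-1-en-1-yl]-8-{[(4-methoxybenzyl)oxy]methyl}-2-methyl-6-oxo-10-[(triethylsilyl)oxy]-9-[(triisopropylsilyl)oxy]deca-2,7-dienoate
Product: 22 methyl (2E,7Z,9R)-5-chloro-7-[(1E)-hept-1-en-1-yl]-8-{[(4-methoxybenzyl)oxy]methyl}-2-methyl-6-oxo-10-[(triethylsilyl)oxy]-9-[(triisopropylsilyl)oxy]deca-2,7-dienoate (both C5 epimers), via lithium enolate 21 (not isolated)
Conditions: LiHMDS, THF, −78 °C; NCS, −78 °C
Reagents that add atoms: N-chlorosuccinimide, O=C1CCC(=O)N1Cl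
Why: The ketone can enolise only toward C5, and the ketone α-protons are more acidic than the γ-protons of the enoate. Electrophilic chlorination of enolate 21 gives the α-chloro ketone; the C5 configuration is irrelevant.

Step 12
Reactants: 22 methyl (2E,7Z,9R)-5-chloro-7-[(1E)-hept-1-en-1-yl]-8-{[(4-methoxybenzyl)oxy]methyl}-2-methyl-6-oxo-10-[(triethylsilyl)oxy]-9-[(triisopropylsilyl)oxy]deca-2,7-dienoate (both C5 epimers)
Product: 24 methyl (2E,7Z,9R)-5-chloro-7-[(1E)-hept-1-en-1-yl]-8-{[(4-methoxybenzyl)oxy]methyl}-2-methyl-6,10-dioxo-9-[(triisopropylsilyl)oxy]deca-2,7-dienoate (both C5 epimers), via alkoxysulfonium chloride 23 (not isolated)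
Conditions: (COCl)2, DMSO, CH2Cl2, −78 to −40 °C; i-Pr2NEt, −78 to −30 °C; cold pH 7 work-up, used crude
Reagents that add atoms: none
Why: Under Swern conditions the chlorosulfonium salt cleaves the primary TES ether, and the alkoxysulfonium salt 23 collapses to the aldehyde on addition of base. The secondary TIPS ether, the PMB ether and the chloro ketone do not react, and the hindered amine at low temperature spares the C3 stereocentre.

Step 13
Reactants: 24 methyl (2E,7Z,9R)-5-chloro-7-[(1E)-hept-1-en-1-yl]-8-{[(4-methoxybenzyl)oxy]methyl}-2-methyl-6,10-dioxo-9-[(triisopropylsilyl)oxy]deca-2,7-dienoate (both C5 epimers)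
Product: 27 methyl (2E)-4-[(1R,5R,6R)-3-[(1E)-hept-1-en-1-yl]-4-{[(4-methoxybenzyl)oxy]methyl}-2-oxo-5-[(triisopropylsilyl)oxy]-7-oxabicyclo[4.1.0]hept-3-en-1-yl]-2-methylbut-2-enoate, via potassium enolate 25 (not isolated), via chlorohydrin alkoxide 26 (not isolated)
Conditions: KHMDS (1.0 equiv), THF, −78 to −20 °C; pH 7 buffer
Reagents that add atoms: none
Why: This is an intramolecular Darzens condensation; the closest known reaction is the base-mediated Darzens reaction of an α-chloro ketone with an aldehyde. KHMDS removes the C5 proton to give enolate 25: the ketone cannot enolise toward the sp2 carbon C1, and C5–H is activated by chlorine and far less hindered than the C3–H of the aldehyde. C5 adds to the C4 aldehyde in a 6-(enolendo)-exo-trig aldol that closes the carbocycle to aldolate 26, and the C4 alkoxide then displaces chloride from C5 with inversion in a 3-exo-tet substitution that closes the oxirane. C4 is controlled by C3: in the Felkin–Anh mode the forming C4–C5 bond is anti to the C3–OTIPS bond, which puts the silyloxy group pseudo-equatorial and the new alkoxide axial, cis to C3–O and anti-periplanar to an axial C5–Cl bond, whereas the 3,4-trans aldolate can reach that alignment only with the silyloxy group 1,3-syn-diaxial to the departing chloride. C5 is fixed by the cis ring fusion that the inversion enforces. The aldol step is reversible, so both C5 epimers of 24 and any aldolate that cannot close return to 25 and drain through the productive channel. The step needs chemoselective enolisation, a non-chelated aldehyde and no silyl transfer to the new alkoxide; the potassium counter-ion and the TIPS ether provide the last two, and one equivalent of base at low temperature protects the C3–H of 24 and of 27. The Z alkene holds C6 and C3 cis, so the chain is pre-folded.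

Step 14
Reactants: 27 methyl (2E)-4-[(1R,5R,6R)-3-[(1E)-hept-1-en-1-yl]-4-{[(4-methoxybenzyl)oxy]methyl}-2-oxo-5-[(triisopropylsilyl)oxy]-7-oxabicyclo[4.1.0]hept-3-en-1-yl]-2-methylbut-2-enoate
Product: 28 (2E)-4-[(1R,5R,6R)-3-[(1E)-hept-1-en-1-yl]-4-{[(4-methoxybenzyl)oxy]methyl}-2-oxo-5-[(triisopropylsilyl)oxy]-7-oxabicyclo[4.1.0]hept-3-en-1-yl]-2-methylbut-2-enoic acid
Conditions: Me3SnOH, ClCH2CH2Cl, 70 °C; cold dilute HCl wash
Reagents that add atoms: trimethyltin hydroxide, C[Sn](C)(C)O
Why: Organotin hydroxide hydrolysis of a methyl ester under essentially neutral conditions, done on the fully protected compound. The epoxy ketone with its base-labile C3–H is not exposed to hydroxide or alkoxide.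

Step 15
Reactants: 28 (2E)-4-[(1R,5R,6R)-3-[(1E)-hept-1-en-1-yl]-4-{[(4-methoxybenzyl)oxy]methyl}-2-oxo-5-[(triisopropylsilyl)oxy]-7-oxabicyclo[4.1.0]hept-3-en-1-yl]-2-methylbut-2-enoic acid
Product: 29 (2E)-4-[(1R,5R,6R)-3-[(1E)-hept-1-en-1-yl]-4-(hydroxymethyl)-2-oxo-5-[(triisopropylsilyl)oxy]-7-oxabicyclo[4.1.0]hept-3-en-1-yl]-2-methylbut-2-enoic acid
Conditions: DDQ, CH2Cl2/pH 7 buffer, 0 °C
Reagents that add atoms: none
Why: Oxidative cleavage of the PMB ether by hydride abstraction and hydrolysis of the oxocarbenium ion. The electron-poor dienone is inert to DDQ, and the C3 silyl ether keeps the secondary allylic alcohol from being oxidised.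

Step 16
Reactants: 29 (2E)-4-[(1R,5R,6R)-3-[(1E)-hept-1-en-1-yl]-4-(hydroxymethyl)-2-oxo-5-[(triisopropylsilyl)oxy]-7-oxabicyclo[4.1.0]hept-3-en-1-yl]-2-methylbut-2-enoic acid
Product: 30 (2E)-4-[(1R,5R,6R)-3-[(1E)-hept-1-en-1-yl]-5-hydroxy-4-(hydroxymethyl)-2-oxo-7-oxabicyclo[4.1.0]hept-3-en-1-yl]-2-methylbut-2-enoic acid (CNP0332048.1)
Conditions: HF·pyridine, pyridine, THF, 0 °C to rt
Reagents that add atoms: none
Why: Fluoride desilylation under buffered, slightly acidic conditions. An α,β-epoxy ketone is deactivated toward acid opening, and no base is present that could remove C3–H.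

## Compound list

1 | (4S)-2,2-dimethyl-1,3-dioxolane-4-carbaldehyde [(S)-glyceraldehyde acetonide] | O=C[C@@H]1COC(C)(C)O1 | starting material
2 | (4R)-4-(2,2-dibromoethenyl)-2,2-dimethyl-1,3-dioxolane | BrC(Br)=C[C@@H]1COC(C)(C)O1 | intermediate
3 | (2R)-4,4-dibromobut-3-ene-1,2-diol | BrC(Br)=C[C@@H](O)CO | intermediate
4 | (2R)-4,4-dibromo-1-[(triethylsilyl)oxy]but-3-en-2-ol | BrC(Br)=C[C@@H](O)CO[Si](CC)(CC)CC | intermediate
5 | (2R)-4,4-dibromo-1-[(triethylsilyl)oxy]-2-[(triisopropylsilyl)oxy]but-3-ene | BrC(Br)=C[C@@H](O[Si](C(C)C)(C(C)C)C(C)C)CO[Si](CC)(CC)CC | intermediate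
6 | {(3R)-4-[(triethylsilyl)oxy]-3-[(triisopropylsilyl)oxy]but-1-yn-1-yl}lithium | [Li]C#C[C@@H](O[Si](C(C)C)(C(C)C)C(C)C)CO[Si](CC)(CC)CC | intermediate (not isolated)
7 | methyl (4R)-5-[(triethylsilyl)oxy]-4-[(triisopropylsilyl)oxy]pent-2-ynoate | COC(=O)C#C[C@@H](O[Si](C(C)C)(C(C)C)C(C)C)CO[Si](CC)(CC)CC | intermediate
8 | (tributylstannyl)methanol | OC[Sn](CCCC)(CCCC)CCCC | starting material
9 | tributyl{[(4-methoxybenzyl)oxy]methyl}stannane | COc1ccc(COC[Sn](CCCC)(CCCC)CCCC)cc1 | intermediate
10 | {[(4-methoxybenzyl)oxy]methyl}lithium | [Li]COCc1ccc(OC)cc1 | intermediate (not isolated)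
11 | lithium bis{[(4-methoxybenzyl)oxy]methyl}cuprate | [Li+].COc1ccc(COC[Cu-]COCc2ccc(OC)cc2)cc1 | intermediate (not isolated)
12 | lithium alkenyl(alkoxymethyl)cuprate from syn addition of 11 to 7 (copper on C1, cis to the new CH2OPMB group; CO2Me cis to C3) | [Li+].COC(=O)/C([Cu-]COCc1ccc(OC)cc1)=C(/COCc1ccc(OC)cc1)[C@@H](O[Si](C(C)C)(C(C)C)C(C)C)CO[Si](CC)(CC)CC | intermediate (not isolated)
13 | methyl (2E,4R)-2-iodo-3-{[(4-methoxybenzyl)oxy]methyl}-5-[(triethylsilyl)oxy]-4-[(triisopropylsilyl)oxy]pent-2-enoate | COC(=O)/C(I)=C(/COCc1ccc(OC)cc1)[C@@H](O[Si](C(C)C)(C(C)C)C(C)C)CO[Si](CC)(CC)CC | intermediate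
14 | (E)-hept-1-en-1-ylboronic acid | CCCCC/C=C/B(O)O | starting material
15 | methyl (2Z,4R)-2-[(1E)-hept-1-en-1-yl]-3-{[(4-methoxybenzyl)oxy]methyl}-5-[(triethylsilyl)oxy]-4-[(triisopropylsilyl)oxy]pent-2-enoate | CCCCC/C=C/C(C(=O)OC)=C(COCc1ccc(OC)cc1)/[C@@H](O[Si](C(C)C)(C(C)C)C(C)C)CO[Si](CC)(CC)CC | intermediate
16 | (2Z,4R)-2-[(1E)-hept-1-en-1-yl]-N-methoxy-3-{[(4-methoxybenzyl)oxy]methyl}-N-methyl-5-[(triethylsilyl)oxy]-4-[(triisopropylsilyl)oxy]pent-2-enamide | CCCCC/C=C/C(C(=O)N(C)OC)=C(COCc1ccc(OC)cc1)/[C@@H](O[Si](C(C)C)(C(C)C)C(C)C)CO[Si](CC)(CC)CC | intermediate (not isolated)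
17 | (3Z,5R)-3-[(1E)-hept-1-en-1-yl]-4-{[(4-methoxybenzyl)oxy]methyl}-6-[(triethylsilyl)oxy]-5-[(triisopropylsilyl)oxy]hex-3-en-2-one | CCCCC/C=C/C(C(C)=O)=C(COCc1ccc(OC)cc1)/[C@@H](O[Si](C(C)C)(C(C)C)C(C)C)CO[Si](CC)(CC)CC | intermediate
18 | methyl (2E)-4-bromo-2-methylbut-2-enoate | COC(=O)/C(C)=C/CBr | starting material
19 | lithium (3Z,5R)-3-[(1E)-hept-1-en-1-yl]-4-{[(4-methoxybenzyl)oxy]methyl}-6-[(triethylsilyl)oxy]-5-[(triisopropylsilyl)oxy]hexa-1,3-dien-2-olate | CCCCC/C=C/C(C(=C)O[Li])=C(COCc1ccc(OC)cc1)/[C@@H](O[Si](C(C)C)(C(C)C)C(C)C)CO[Si](CC)(CC)CC | intermediate (not isolated)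
20 | methyl (2E,7Z,9R)-7-[(1E)-hept-1-en-1-yl]-8-{[(4-methoxybenzyl)oxy]methyl}-2-methyl-6-oxo-10-[(triethylsilyl)oxy]-9-[(triisopropylsilyl)oxy]deca-2,7-dienoate | CCCCC/C=C/C(C(=O)CC/C=C(\C)C(=O)OC)=C(COCc1ccc(OC)cc1)/[C@@H](O[Si](C(C)C)(C(C)C)C(C)C)CO[Si](CC)(CC)CC | intermediate
21 | lithium enolate of 20 (C5=C6 enolate, lithium on the C6 oxygen, geometry not defined) | CCCCC/C=C/C(C(O[Li])=CC/C=C(\C)C(=O)OC)=C(COCc1ccc(OC)cc1)/[C@@H](O[Si](C(C)C)(C(C)C)C(C)C)CO[Si](CC)(CC)CC | intermediate (not isolated)
22 | methyl (2E,7Z,9R)-5-chloro-7-[(1E)-hept-1-en-1-yl]-8-{[(4-methoxybenzyl)oxy]methyl}-2-methyl-6-oxo-10-[(triethylsilyl)oxy]-9-[(triisopropylsilyl)oxy]deca-2,7-dienoate (both C5 epimers) | CCCCC/C=C/C(C(=O)C(Cl)C/C=C(\C)C(=O)OC)=C(COCc1ccc(OC)cc1)/[C@@H](O[Si](C(C)C)(C(C)C)C(C)C)CO[Si](CC)(CC)CC | intermediate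
23 | dimethyl(alkoxy)sulfonium chloride of 22 (the C4 oxygen bound to SMe2+ in place of SiEt3) | CCCCC/C=C/C(C(=O)C(Cl)C/C=C(\C)C(=O)OC)=C(COCc1ccc(OC)cc1)/[C@@H](O[Si](C(C)C)(C(C)C)C(C)C)CO[S+](C)C.[Cl-] | intermediate (not isolated)
24 | methyl (2E,7Z,9R)-5-chloro-7-[(1E)-hept-1-en-1-yl]-8-{[(4-methoxybenzyl)oxy]methyl}-2-methyl-6,10-dioxo-9-[(triisopropylsilyl)oxy]deca-2,7-dienoate (both C5 epimers; precursor of the key step) | CCCCC/C=C/C(C(=O)C(Cl)C/C=C(\C)C(=O)OC)=C(COCc1ccc(OC)cc1)/[C@@H](O[Si](C(C)C)(C(C)C)C(C)C)C=O | intermediate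
25 | potassium enolate of 24 (C5=C6 enolate, chlorine on C5, geometry not defined) | CCCCC/C=C/C(C(O[K])=C(Cl)C/C=C(\C)C(=O)OC)=C(COCc1ccc(OC)cc1)/[C@@H](O[Si](C(C)C)(C(C)C)C(C)C)C=O | intermediate (not isolated)
26 | potassium (1R,2S,6R)-2-chloro-4-[(1E)-hept-1-en-1-yl]-2-[(2E)-4-methoxy-3-methyl-4-oxobut-2-en-1-yl]-5-{[(4-methoxybenzyl)oxy]methyl}-3-oxo-6-[(triisopropylsilyl)oxy]cyclohex-4-en-1-olate (alkoxide cis to the silyloxy group, trans to chlorine) | CCCCC/C=C/C1=C(COCc2ccc(OC)cc2)[C@@H](O[Si](C(C)C)(C(C)C)C(C)C)[C@@H](O[K])[C@@](Cl)(C/C=C(\C)C(=O)OC)C1=O | intermediate (not isolated)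
27 | methyl (2E)-4-[(1R,5R,6R)-3-[(1E)-hept-1-en-1-yl]-4-{[(4-methoxybenzyl)oxy]methyl}-2-oxo-5-[(triisopropylsilyl)oxy]-7-oxabicyclo[4.1.0]hept-3-en-1-yl]-2-methylbut-2-enoate | CCCCC/C=C/C1=C(COCc2ccc(OC)cc2)[C@@H](O[Si](C(C)C)(C(C)C)C(C)C)[C@H]2O[C@@]2(C/C=C(\C)C(=O)OC)C1=O | intermediate
28 | (2E)-4-[(1R,5R,6R)-3-[(1E)-hept-1-en-1-yl]-4-{[(4-methoxybenzyl)oxy]methyl}-2-oxo-5-[(triisopropylsilyl)oxy]-7-oxabicyclo[4.1.0]hept-3-en-1-yl]-2-methylbut-2-enoic acid | CCCCC/C=C/C1=C(COCc2ccc(OC)cc2)[C@@H](O[Si](C(C)C)(C(C)C)C(C)C)[C@H]2O[C@@]2(C/C=C(\C)C(=O)O)C1=O | intermediate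
29 | (2E)-4-[(1R,5R,6R)-3-[(1E)-hept-1-en-1-yl]-4-(hydroxymethyl)-2-oxo-5-[(triisopropylsilyl)oxy]-7-oxabicyclo[4.1.0]hept-3-en-1-yl]-2-methylbut-2-enoic acid | CCCCC/C=C/C1=C(CO)[C@@H](O[Si](C(C)C)(C(C)C)C(C)C)[C@H]2O[C@@]2(C/C=C(\C)C(=O)O)C1=O | intermediate
30 | (2E)-4-[(1R,5R,6R)-3-[(1E)-hept-1-en-1-yl]-5-hydroxy-4-(hydroxymethyl)-2-oxo-7-oxabicyclo[4.1.0]hept-3-en-1-yl]-2-methylbut-2-enoic acid (CNP0332048.1) | CCCCC/C=C/C1=C(CO)[C@@H](O)[C@H]2O[C@@]2(C/C=C(\C)C(=O)O)C1=O | target

## Step count and least certain steps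

Total: 16 steps. Longest linear sequence: 15 steps (steps 1–5 and 7–16, from 1 to 30); step 6 is a one-step branch.

**Step 13 (key step).** Three processes can spoil it: loss of configuration at C3 by enolisation of the α-silyloxy aldehyde, which holds the other acidic C–H of 24; γ-deprotonation of 27 by surplus base, followed by opening of the oxirane to a hydroxy dienone; and poor facial selectivity at C4, because allylic 1,2-strain between a pseudo-equatorial silyloxy group on C3 and the C2 substituent works against the Felkin-type aldolate, so that closure through the 3,4-trans aldolate could compete. Fallback: separate the two bond formations and avoid a strong base. From 24, soft enolisation of the chloro ketone with dicyclohexylboron chloride and i-Pr2NEt in CH2Cl2 at −78 °C should give a boron aldolate that cannot close. Non-oxidative work-up would give the chlorohydrin methyl (2E)-4-[(1S,5R,6R)-1-chloro-3-[(1E)-hept-1-en-1-yl]-6-hydroxy-4-{[(4-methoxybenzyl)oxy]methyl}-2-oxo-5-[(triisopropylsilyl)oxy]cyclohex-3-en-1-yl]-2-methylbut-2-enoate F1, whose C4 epimers can be separated. Brief treatment of F1 with K2CO3 in MeOH at 0 °C should close the oxirane and return to 27.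

**Step 7.** The α-alkoxymethyl ligand may transfer sluggishly (such cuprates are less nucleophilic and thermally fragile), and the alkenylcuprate may lose its geometry through the copper allenolate before iodination. Fallback: bring in C7 as a vinyl group. From 7, lithium divinylcuprate at −78 °C followed by iodine should give methyl (2E,4R)-3-ethenyl-2-iodo-5-[(triethylsilyl)oxy]-4-[(triisopropylsilyl)oxy]pent-2-enoate F2. Ozonolysis of the terminal alkene only (O3, pyridine, CH2Cl2/MeOH, −78 °C, then Me2S) should give methyl (2Z,4R)-3-formyl-2-iodo-5-[(triethylsilyl)oxy]-4-[(triisopropylsilyl)oxy]pent-2-enoate F3. Luche reduction should give methyl (2E,4R)-3-(hydroxymethyl)-2-iodo-5-[(triethylsilyl)oxy]-4-[(triisopropylsilyl)oxy]pent-2-enoate F4. Etherification with 4-methoxybenzyl trichloroacetimidate and catalytic La(OTf)3 should rejoin the route at 13.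

**Step 9.** Acyl substitution may stop short, because the ester carbonyl is twisted out of conjugation and flanked by the heptenyl group and the cis C3 substituent. Fallback: go through the aldehyde. From 15, DIBAL-H at −78 °C should give (2Z,4R)-2-[(1E)-hept-1-en-1-yl]-3-{[(4-methoxybenzyl)oxy]methyl}-5-[(triethylsilyl)oxy]-4-[(triisopropylsilyl)oxy]pent-2-en-1-ol F5. Dess–Martin oxidation should give (2Z,4R)-2-[(1E)-hept-1-en-1-yl]-3-{[(4-methoxybenzyl)oxy]methyl}-5-[(triethylsilyl)oxy]-4-[(triisopropylsilyl)oxy]pent-2-enal F6. MeMgBr should give (3Z,5R)-3-[(1E)-hept-1-en-1-yl]-4-{[(4-methoxybenzyl)oxy]methyl}-6-[(triethylsilyl)oxy]-5-[(triisopropylsilyl)oxy]hex-3-en-2-ol F7 as a mixture of carbinol epimers, and a second Dess–Martin oxidation should return to 17.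

**Step 10.** The γ-bromo enoate is also a Michael acceptor, so conjugate addition with cyclopropane closure, SN2′ attack or proton transfer leading to double alkylation may compete with SN2 substitution. Fallback: build the enoate after the C–C bond. From 17, enolate 19 should be alkylated with allyl bromide to (6Z,8R)-6-[(1E)-hept-1-en-1-yl]-7-{[(4-methoxybenzyl)oxy]methyl}-9-[(triethylsilyl)oxy]-8-[(triisopropylsilyl)oxy]nona-1,6-dien-5-one F8. Cross-metathesis of the terminal alkene of F8 with methyl methacrylate (Hoveyda–Grubbs second-generation catalyst, CH2Cl2, 40 °C) should give the E-enoate and return to 20; the hindered, electron-poor diene should react far more slowly than the terminal alkene.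

**Step 14.** Hydrolysis of the conjugated ester may be slow, and prolonged heating with the Lewis acidic tin reagent may open or eliminate the epoxy ketone. Fallback: exchange the ester group while the molecule is still robust. From 20, LiOH in THF/H2O should give (2E,7Z,9R)-7-[(1E)-hept-1-en-1-yl]-8-{[(4-methoxybenzyl)oxy]methyl}-2-methyl-6-oxo-10-[(triethylsilyl)oxy]-9-[(triisopropylsilyl)oxy]deca-2,7-dienoic acid F9, and allyl bromide with K2CO3 in DMF should turn it into the allyl ester prop-2-en-1-yl (2E,7Z,9R)-7-[(1E)-hept-1-en-1-yl]-8-{[(4-methoxybenzyl)oxy]methyl}-2-methyl-6-oxo-10-[(triethylsilyl)oxy]-9-[(triisopropylsilyl)oxy]deca-2,7-dienoate F10. The conditions of steps 11, 12 and 13 should then give in turn the chloro ketone prop-2-en-1-yl (2E,7Z,9R)-5-chloro-7-[(1E)-hept-1-en-1-yl]-8-{[(4-methoxybenzyl)oxy]methyl}-2-methyl-6-oxo-10-[(triethylsilyl)oxy]-9-[(triisopropylsilyl)oxy]deca-2,7-dienoate F11, the aldehyde prop-2-en-1-yl (2E,7Z,9R)-5-chloro-7-[(1E)-hept-1-en-1-yl]-8-{[(4-methoxybenzyl)oxy]methyl}-2-methyl-6,10-dioxo-9-[(triisopropylsilyl)oxy]deca-2,7-dienoate F12 and the epoxy enone prop-2-en-1-yl (2E)-4-[(1R,5R,6R)-3-[(1E)-hept-1-en-1-yl]-4-{[(4-methoxybenzyl)oxy]methyl}-2-oxo-5-[(triisopropylsilyl)oxy]-7-oxabicyclo[4.1.0]hept-3-en-1-yl]-2-methylbut-2-enoate F13. Pd(PPh3)4 and morpholine at room temperature should then remove the allyl group under neutral conditions and rejoin the route at 28.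

## Further compounds

F1 | step 13 | methyl (2E)-4-[(1S,5R,6R)-1-chloro-3-[(1E)-hept-1-en-1-yl]-6-hydroxy-4-{[(4-methoxybenzyl)oxy]methyl}-2-oxo-5-[(triisopropylsilyl)oxy]cyclohex-3-en-1-yl]-2-methylbut-2-enoate | CCCCC/C=C/C1=C(COCc2ccc(OC)cc2)[C@@H](O[Si](C(C)C)(C(C)C)C(C)C)[C@@H](O)[C@@](Cl)(C/C=C(\C)C(=O)OC)C1=O
F2 | step 7 | methyl (2E,4R)-3-ethenyl-2-iodo-5-[(triethylsilyl)oxy]-4-[(triisopropylsilyl)oxy]pent-2-enoate | COC(=O)/C(I)=C(/C=C)[C@@H](O[Si](C(C)C)(C(C)C)C(C)C)CO[Si](CC)(CC)CC
F3 | step 7 | methyl (2Z,4R)-3-formyl-2-iodo-5-[(triethylsilyl)oxy]-4-[(triisopropylsilyl)oxy]pent-2-enoate | COC(=O)/C(I)=C(/C=O)[C@@H](O[Si](C(C)C)(C(C)C)C(C)C)CO[Si](CC)(CC)CC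
F4 | step 7 | methyl (2E,4R)-3-(hydroxymethyl)-2-iodo-5-[(triethylsilyl)oxy]-4-[(triisopropylsilyl)oxy]pent-2-enoate | COC(=O)/C(I)=C(/CO)[C@@H](O[Si](C(C)C)(C(C)C)C(C)C)CO[Si](CC)(CC)CC
F5 | step 9 | (2Z,4R)-2-[(1E)-hept-1-en-1-yl]-3-{[(4-methoxybenzyl)oxy]methyl}-5-[(triethylsilyl)oxy]-4-[(triisopropylsilyl)oxy]pent-2-en-1-ol | CCCCC/C=C/C(CO)=C(COCc1ccc(OC)cc1)/[C@@H](O[Si](C(C)C)(C(C)C)C(C)C)CO[Si](CC)(CC)CC
F6 | step 9 | (2Z,4R)-2-[(1E)-hept-1-en-1-yl]-3-{[(4-methoxybenzyl)oxy]methyl}-5-[(triethylsilyl)oxy]-4-[(triisopropylsilyl)oxy]pent-2-enal | CCCCC/C=C/C(C=O)=C(COCc1ccc(OC)cc1)/[C@@H](O[Si](C(C)C)(C(C)C)C(C)C)CO[Si](CC)(CC)CC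
F7 | step 9 | (3Z,5R)-3-[(1E)-hept-1-en-1-yl]-4-{[(4-methoxybenzyl)oxy]methyl}-6-[(triethylsilyl)oxy]-5-[(triisopropylsilyl)oxy]hex-3-en-2-ol (both C2 epimers) | CCCCC/C=C/C(C(C)O)=C(COCc1ccc(OC)cc1)/[C@@H](O[Si](C(C)C)(C(C)C)C(C)C)CO[Si](CC)(CC)CC
F8 | step 10 | (6Z,8R)-6-[(1E)-hept-1-en-1-yl]-7-{[(4-methoxybenzyl)oxy]methyl}-9-[(triethylsilyl)oxy]-8-[(triisopropylsilyl)oxy]nona-1,6-dien-5-one | CCCCC/C=C/C(C(=O)CCC=C)=C(COCc1ccc(OC)cc1)/[C@@H](O[Si](C(C)C)(C(C)C)C(C)C)CO[Si](CC)(CC)CC
F9 | step 14 | (2E,7Z,9R)-7-[(1E)-hept-1-en-1-yl]-8-{[(4-methoxybenzyl)oxy]methyl}-2-methyl-6-oxo-10-[(triethylsilyl)oxy]-9-[(triisopropylsilyl)oxy]deca-2,7-dienoic acid | CCCCC/C=C/C(C(=O)CC/C=C(\C)C(=O)O)=C(COCc1ccc(OC)cc1)/[C@@H](O[Si](C(C)C)(C(C)C)C(C)C)CO[Si](CC)(CC)CC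
F10 | step 14 | prop-2-en-1-yl (2E,7Z,9R)-7-[(1E)-hept-1-en-1-yl]-8-{[(4-methoxybenzyl)oxy]methyl}-2-methyl-6-oxo-10-[(triethylsilyl)oxy]-9-[(triisopropylsilyl)oxy]deca-2,7-dienoate | CCCCC/C=C/C(C(=O)CC/C=C(\C)C(=O)OCC=C)=C(COCc1ccc(OC)cc1)/[C@@H](O[Si](C(C)C)(C(C)C)C(C)C)CO[Si](CC)(CC)CC
F11 | step 14 | prop-2-en-1-yl (2E,7Z,9R)-5-chloro-7-[(1E)-hept-1-en-1-yl]-8-{[(4-methoxybenzyl)oxy]methyl}-2-methyl-6-oxo-10-[(triethylsilyl)oxy]-9-[(triisopropylsilyl)oxy]deca-2,7-dienoate (both C5 epimers) | CCCCC/C=C/C(C(=O)C(Cl)C/C=C(\C)C(=O)OCC=C)=C(COCc1ccc(OC)cc1)/[C@@H](O[Si](C(C)C)(C(C)C)C(C)C)CO[Si](CC)(CC)CC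
F12 | step 14 | prop-2-en-1-yl (2E,7Z,9R)-5-chloro-7-[(1E)-hept-1-en-1-yl]-8-{[(4-methoxybenzyl)oxy]methyl}-2-methyl-6,10-dioxo-9-[(triisopropylsilyl)oxy]deca-2,7-dienoate (both C5 epimers) | CCCCC/C=C/C(C(=O)C(Cl)C/C=C(\C)C(=O)OCC=C)=C(COCc1ccc(OC)cc1)/[C@@H](O[Si](C(C)C)(C(C)C)C(C)C)C=O
F13 | step 14 | prop-2-en-1-yl (2E)-4-[(1R,5R,6R)-3-[(1E)-hept-1-en-1-yl]-4-{[(4-methoxybenzyl)oxy]methyl}-2-oxo-5-[(triisopropylsilyl)oxy]-7-oxabicyclo[4.1.0]hept-3-en-1-yl]-2-methylbut-2-enoate | CCCCC/C=C/C1=C(COCc2ccc(OC)cc2)[C@@H](O[Si](C(C)C)(C(C)C)C(C)C)[C@H]2O[C@@]2(C/C=C(\C)C(=O)OCC=C)C1=O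
A1 | alternative 1 | 1-bromo-4-iodobenzene | Brc1ccc(I)cc1
A2 | alternative 1 | cis-3-bromo-6-iodocyclohexa-3,5-diene-1,2-diol | C1=C(I)[C@@H](O)[C@@H](O)C(Br)=C1
A3 | alternative 2 | 2-(N-methyliminodiacetato)boryl-3-[(2E)-4-methoxy-3-methyl-4-oxobut-2-en-1-yl]furan | COC(=O)/C(C)=C/Cc1ccoc1[B-]23OC(=O)C[N+]2(C)CC(=O)O3
A4 | alternative 2 | 4-[(tert-butyldimethylsilyl)oxy]but-2-ynal | O=CC#CCO[Si](C)(C)C(C)(C)C
A5 | alternative 2 | bridgehead-borylated 7-oxanorbornadiene carbaldehyde (formyl on C1, CH2OTBS on C2, oxygen bridge from C3 to C6, side chain on C5, boron on C6) | O=CC1=C(CO[Si](C)(C)C(C)(C)C)[C@@H]2C=C(C/C=C(\C)C(=O)OC)[C@@]1([B-]34OC(=O)C[N+]3(C)CC(=O)O4)O2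
A6 | alternative 3 | trimethylsilyl enol ether (C6=C2) of the epoxycyclopentanone carrying CH2OTBS on C2, OTBS on C3 and the enoate chain on C5 | C[Si](C)(C)OC1=C(CO[Si](C)(C)C(C)(C)C)[C@@H](O[Si](C)(C)C(C)(C)C)[C@H]2O[C@@]12C/C=C(\C)C(=O)OC
A7 | alternative 3 | C1-bromo epoxycyclohexenone | BrC1=C(CO[Si](C)(C)C(C)(C)C)[C@@H](O[Si](C)(C)C(C)(C)C)[C@H]2O[C@@]2(C/C=C(\C)C(=O)OC)C1=O
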